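**Retrosynthetic overview**

- The strategy rests on the benzene ring of 15 (C1 OAc, C2 OH, C3 H, C4 OH, C5 H, C6 pentadecyl): C5–C6 is the one ring bond joining two oxygen-free carbons, so it is disconnected as an alkene. The arene is reached by enolisation of ene-dione 14, which comes from oxidation of cyclic ketol 13.
- 13 comes from ring-closing metathesis of the open-chain diene 12. The acetate already sits on the sp3 carbinol that becomes C1, so the three ring oxygens never have to be told apart as phenols.
- 12 comes from a methyl-side boron aldol of acetoxy ketone 8 with acrolein 9. 8 comes from ketol 7, assembled from 1-ethoxyvinyllithium 4 (from 3) and enal 2 (α-methylenation of 1).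
- Ring order: the single six-membered carbocycle is closed in step 5 and aromatised in step 6.

Key step: step 5

Remark on the chemistry: 15 is achiral, so the carbinol centres of 5 to 8 and 10 to 14 are carried as racemates or diastereomer mixtures; heptadecanal is taken as a purchased aldehyde.

**Route**

Step 1
Reactants: 1 heptadecanal
Product: 2 2-methylideneheptadecanal
Conditions: 37% aq. HCHO, pyrrolidine (10 mol%), EtCO2H (10 mol%), i-PrOH, 45 °C
Reagents that add atoms: formaldehyde, C=O
Why: Organocatalytic Mannich-type α-methylenation, in which the pyrrolidine enamine of 1 adds to the formaldehyde iminium ion and the Mannich base loses pyrrolidine; 1 has a single α-CH2, so only one 2-substituted acrolein can form.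

Step 2
Reactants: 2 2-methylideneheptadecanal; 3 ethyl vinyl ether
Product: 7 3-hydroxy-4-methylidenenonadecan-2-one (racemic), via 1-ethoxyvinyllithium 4 (not isolated), via lithium alkoxide 5 (not isolated), via ethoxyvinyl carbinol 6 (not isolated)
Conditions: 3, t-BuLi, THF, -78 → 0 °C; then 2, -78 °C; then 1 M aq. HCl, THF, 0 °C
Reagents that add atoms: water, O
Why: α-Lithiated ethyl vinyl ether is an acetyl anion equivalent that adds 1,2 to the enal at low temperature, and cold dilute acid hydrolyses the enol ether to the methyl ketone before the ketol can isomerise; the new carbinol centre forms racemic and is erased in step 6.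

Step 3
Reactants: 7 3-hydroxy-4-methylidenenonadecan-2-one
Product: 8 4-methylidene-2-oxononadecan-3-yl acetate (racemic)
Conditions: Ac2O, pyridine, DMAP (5 mol%), CH2Cl2, 0 °C
Reagents that add atoms: acetic anhydride, CC(=O)OC(C)=O
Why: DMAP-catalysed acylation of a secondary alcohol, run cold with pyridine as the only base so that the C–H that is both allylic and α to the ketone is not removed.

Step 4
Reactants: 8 4-methylidene-2-oxononadecan-3-yl acetate; 9 acrolein
Product: 12 6-hydroxy-4-oxo-2-pentadecylocta-1,7-dien-3-yl acetate (mixture of diastereomers), via boron enolate 10 (not isolated), via boron aldolate 11 (not isolated)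
Conditions: (c-Hex)2BCl, Et3N, Et2O, -78 °C; then 9, -78 → -20 °C; then MeOH, pH 7 buffer, 30% H2O2, 0 °C
Reagents that add atoms: none
Why: Boron-mediated aldol addition, in which (c-Hex)2BCl/Et3N enolises the ketone kinetically at the unhindered methyl group and not at the tertiary acetoxy-bearing carbon, leaves the ester untouched, and adds 1,2 to acrolein through a cyclic six-membered transition state; the new carbinol centre is formed without control and is carried as a mixture because step 6 oxidises it.

Step 5
Reactants: 12 6-hydroxy-4-oxo-2-pentadecylocta-1,7-dien-3-yl acetate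
Product: 13 4-hydroxy-6-oxo-2-pentadecylcyclohex-2-en-1-yl acetate (mixture of diastereomers)
Conditions: second-generation Grubbs catalyst RuCl2(H2IMes)(PCy3)(=CHPh) (5 mol%), 1,4-benzoquinone (10 mol%), CH2Cl2 (0.005 M), 40 °C
Reagents that add atoms: none
Why: The benzylidene complex exchanges first at the unhindered vinyl group beside the free carbinol, the new alkylidene adds across the 1,1-disubstituted alkene in an intramolecular [2+2] cycloaddition, and cycloreversion of the ruthenacyclobutane gives the trisubstituted alkene (the future C5=C6) and a ruthenium methylidene that continues the cycle, with ethylene lost overall. The closest known reaction type is ring-closing metathesis of a monosubstituted with a 1,1-disubstituted alkene to a trisubstituted cyclohexene, as used in metathesis routes to phenol precursors. The one ring closed is a six-membered carbocycle, formed by alkene metathesis across a four-atom tether of sp3 and carbonyl carbons. No stereocentre is created, and the two carbinol centres are only carried along, since both become sp2 in step 6. The step needs cyclisation to outrun cross-metathesis and must avoid loss of water from the β-hydroxy ketone and ruthenium hydride isomerisation of the allylic alcohol. High dilution, the reluctance of the 1,1-disubstituted alkene to homodimerise, the neutral medium and the benzoquinone additive should secure this, and 13 is passed quickly through neutral silica and used at once.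

Step 6
Reactants: 13 4-hydroxy-6-oxo-2-pentadecylcyclohex-2-en-1-yl acetate
Product: 15 2,4-dihydroxy-6-pentadecylphenyl acetate, via ene-dione 14 (not isolated)
Conditions: Dess–Martin periodinane (1.1 equiv), CH2Cl2, 0 °C → rt; pH 7 buffer work-up
Reagents that add atoms: none
Why: Dess–Martin oxidation of the secondary allylic alcohol gives ene-dione 14, whose ring holds two ketones and one alkene and is therefore the keto tautomer of the arene, so enolisation of the CH2 between the carbonyls and then of the acetoxy-bearing CH, catalysed by the acetic acid released, should give the phenol; with no base present the acetate should stay on O1 and not shift to the neighbouring O2 hydroxyl.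

**Compound list**

1 | heptadecanal | CCCCCCCCCCCCCCCCC=O | starting material
2 | 2-methylideneheptadecanal | CCCCCCCCCCCCCCCC(=C)C=O | intermediate
3 | ethyl vinyl ether | C=COCC | starting material
4 | 1-ethoxyvinyllithium | [Li]C(=C)OCC | intermediate (not isolated)
5 | lithium 2-ethoxy-4-methylidenenonadec-1-en-3-olate (racemic) | CCCCCCCCCCCCCCCC(=C)C(O[Li])C(=C)OCC | intermediate (not isolated)
6 | 2-ethoxy-4-methylidenenonadec-1-en-3-ol (racemic) | CCCCCCCCCCCCCCCC(=C)C(O)C(=C)OCC | intermediate (not isolated)
7 | 3-hydroxy-4-methylidenenonadecan-2-one (racemic) | CCCCCCCCCCCCCCCC(=C)C(O)C(C)=O | intermediate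
8 | 4-methylidene-2-oxononadecan-3-yl acetate (racemic) | CCCCCCCCCCCCCCCC(=C)C(OC(C)=O)C(C)=O | intermediate
9 | acrolein | C=CC=O | starting material
10 | 2-[(dicyclohexylboranyl)oxy]-4-methylidenenonadec-1-en-3-yl acetate (racemic) | CCCCCCCCCCCCCCCC(=C)C(OC(C)=O)C(=C)OB(C1CCCCC1)C1CCCCC1 | intermediate (not isolated)
11 | 6-[(dicyclohexylboranyl)oxy]-4-oxo-2-pentadecylocta-1,7-dien-3-yl acetate (mixture of diastereomers) | CCCCCCCCCCCCCCCC(=C)C(OC(C)=O)C(=O)CC(OB(C1CCCCC1)C1CCCCC1)C=C | intermediate (not isolated)
12 | 6-hydroxy-4-oxo-2-pentadecylocta-1,7-dien-3-yl acetate (mixture of diastereomers) | CCCCCCCCCCCCCCCC(=C)C(OC(C)=O)C(=O)CC(O)C=C | intermediate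
13 | 4-hydroxy-6-oxo-2-pentadecylcyclohex-2-en-1-yl acetate (mixture of diastereomers) | CCCCCCCCCCCCCCCC1=CC(O)CC(=O)C1OC(C)=O | intermediate
14 | 4,6-dioxo-2-pentadecylcyclohex-2-en-1-yl acetate (racemic) | CCCCCCCCCCCCCCCC1=CC(=O)CC(=O)C1OC(C)=O | intermediate (not isolated)
15 | 2,4-dihydroxy-6-pentadecylphenyl acetate | CCCCCCCCCCCCCCCc1cc(O)cc(O)c1OC(C)=O | target

**Step count**

Total step count: 6. Longest linear sequence: 6 steps (1 → 15).

**Steps most likely to fail**

1. Step 5. The ruthenium alkylidene may be held back by chelation to the hydroxy ketone, ruthenium hydrides may isomerise the allylic alcohol to an ethyl ketone, or the ketol may lose water on the way to a deoxygenated phenol. The fallback sets out from 12 and masks the carbinol first. TESCl and imidazole in CH2Cl2 at 0 °C should give 4-oxo-2-pentadecyl-6-[(triethylsilyl)oxy]octa-1,7-dien-3-yl acetate F1. Ring closure with the second-generation Hoveyda–Grubbs catalyst RuCl2(H2IMes)(=CH-C6H4-2-OiPr) in toluene at 80 °C should give 6-oxo-2-pentadecyl-4-[(triethylsilyl)oxy]cyclohex-2-en-1-yl acetate F2. HF·pyridine in THF/pyridine at 0 °C removes the silyl group and the route is rejoined at 13.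

2. Step 4. Enolisation may occur toward the acetoxy-bearing carbon, which is allylic and doubly activated, followed by migration of the alkene into conjugation or bond formation at the wrong carbon; the enolate may also attack the acetate. The fallback sets out from 7 and uses a silyl ether, for which methyl-side kinetic enolisation is secure, at the cost of a protecting-group exchange.
   - TESCl and imidazole in DMF give 4-methylidene-3-[(triethylsilyl)oxy]nonadecan-2-one F3.
   - LiN(i-Pr)2 in THF at -78 °C forms lithium 4-methylidene-3-[(triethylsilyl)oxy]nonadec-1-en-2-olate F4. Acrolein 9 adds to it to give lithium 3-oxo-7-pentadecyl-6-[(triethylsilyl)oxy]octa-1,7-dien-4-olate F5, and an acetic acid quench releases 6-hydroxy-2-pentadecyl-3-[(triethylsilyl)oxy]octa-1,7-dien-4-one F6.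
   - TBSOTf and 2,6-lutidine in CH2Cl2 at -78 °C give 6-[(tert-butyldimethylsilyl)oxy]-2-pentadecyl-3-[(triethylsilyl)oxy]octa-1,7-dien-4-one F7.
   - PPTS in MeOH/CH2Cl2 at 0 °C removes only the triethylsilyl group to give 6-[(tert-butyldimethylsilyl)oxy]-3-hydroxy-2-pentadecylocta-1,7-dien-4-one F8.
   - Ac2O, pyridine and DMAP give 6-[(tert-butyldimethylsilyl)oxy]-4-oxo-2-pentadecylocta-1,7-dien-3-yl acetate F9.
   - HF·pyridine in THF then frees the carbinol and the route is rejoined at 12.

3. Step 6. The electron-rich phenol may be oxidised further as it forms, the acetyl group may shift to the neighbouring phenol oxygen if any base is present, and the ketol may dehydrate before it is oxidised. The fallback sets out from 12 and reverses the order of oxidation and ring closure, so that no oxidant meets the phenol. Dess–Martin periodinane in CH2Cl2 at 0 °C should oxidise the open-chain carbinol to 4,6-dioxo-2-pentadecylocta-1,7-dien-3-yl acetate F10, which should exist largely as its enol. Ring-closing metathesis with the second-generation Hoveyda–Grubbs catalyst RuCl2(H2IMes)(=CH-C6H4-2-OiPr) in CH2Cl2 at 40 °C then gives ene-dione 14 directly, where the route is rejoined; 14 enolises to 15 under neutral, non-oxidising conditions.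

**Further compounds**

F1 | step 5 | 4-oxo-2-pentadecyl-6-[(triethylsilyl)oxy]octa-1,7-dien-3-yl acetate | CCCCCCCCCCCCCCCC(=C)C(OC(C)=O)C(=O)CC(O[Si](CC)(CC)CC)C=C
F2 | step 5 | 6-oxo-2-pentadecyl-4-[(triethylsilyl)oxy]cyclohex-2-en-1-yl acetate | CCCCCCCCCCCCCCCC1=CC(O[Si](CC)(CC)CC)CC(=O)C1OC(C)=O
F3 | step 4 | 4-methylidene-3-[(triethylsilyl)oxy]nonadecan-2-one | CCCCCCCCCCCCCCCC(=C)C(O[Si](CC)(CC)CC)C(C)=O
F4 | step 4 | lithium 4-methylidene-3-[(triethylsilyl)oxy]nonadec-1-en-2-olate | CCCCCCCCCCCCCCCC(=C)C(O[Si](CC)(CC)CC)C(=C)O[Li]
F5 | step 4 | lithium 3-oxo-7-pentadecyl-6-[(triethylsilyl)oxy]octa-1,7-dien-4-olate | CCCCCCCCCCCCCCCC(=C)C(O[Si](CC)(CC)CC)C(=O)CC(O[Li])C=C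
F6 | step 4 | 6-hydroxy-2-pentadecyl-3-[(triethylsilyl)oxy]octa-1,7-dien-4-one | CCCCCCCCCCCCCCCC(=C)C(O[Si](CC)(CC)CC)C(=O)CC(O)C=C
F7 | step 4 | 6-[(tert-butyldimethylsilyl)oxy]-2-pentadecyl-3-[(triethylsilyl)oxy]octa-1,7-dien-4-one | CCCCCCCCCCCCCCCC(=C)C(O[Si](CC)(CC)CC)C(=O)CC(O[Si](C)(C)C(C)(C)C)C=C
F8 | step 4 | 6-[(tert-butyldimethylsilyl)oxy]-3-hydroxy-2-pentadecylocta-1,7-dien-4-one | CCCCCCCCCCCCCCCC(=C)C(O)C(=O)CC(O[Si](C)(C)C(C)(C)C)C=C
F9 | step 4 | 6-[(tert-butyldimethylsilyl)oxy]-4-oxo-2-pentadecylocta-1,7-dien-3-yl acetate | CCCCCCCCCCCCCCCC(=C)C(OC(C)=O)C(=O)CC(O[Si](C)(C)C(C)(C)C)C=C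
F10 | step 6 | 4,6-dioxo-2-pentadecylocta-1,7-dien-3-yl acetate | CCCCCCCCCCCCCCCC(=C)C(OC(C)=O)C(=O)CC(=O)C=C
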